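## Retrosynthetic overview

1. Locants: furanone O–C1=C2H–C3(=O)–C4(CH3)–O; C5H2; lactone O–C6H; ring-fusion C7H; C8H–O-acyl; C9H–OH; C10H–CH3; C11=C13H2; lactone C12=O. 28 ⇐ 27 ⇐ 26: once the skeleton is complete only the oxygen substituents at C8 (isobutyrate on) and C9 (PMB off) are adjusted.
2. 26 ⇐ 24 by the C7–C8 bond. The α-methylene-γ-butyrolactone whose β-carbon C7 carries the oxygenated carbon C8 is a homoallylic alcohol (C13=C11–C7–C8–O), the retron of a carbonyl allylation by a 3-(bromomethyl)but-2-enolide. This bond lies in the nine-membered oxa-ring C6–C5–C4–O–C1–C10–C9–C8–C7, which is closed last; C7, C8 and the exo-methylene arise in the same operation.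
3. 24 ⇐ 19: but-2-enolide by esterification of C6–OH with 2-(bromomethyl)acrylic acid and ring-closing metathesis. 19 ⇐ 18: 3(2H)-furanone by gold-catalysed 5-endo-dig cyclisation of the C4-hydroxy ynone.
4. 18 ⇐ lactone 8 (C3–C7; C6 from the glutamic-acid pool, C4 by enolate hydroxylation; the γ-lactone C3(=O)–O–C6 is a temporary ring, opened in step 11) + alkyne 15 (C1, C2, C8–C10; C9/C10 from asymmetric epoxidation of crotyl alcohol and C3-selective alkynylalane opening).
5. Ring order: furanone (step 12) → but-2-enolide (step 14) → nine-membered oxa-ring (step 17).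

Key step: step 17

Remark: 5 may contain its C3 epimer and 13 is an epimer mixture at the acetal carbon; both are inconsequential because these centres are erased in steps 4 and 9.

## Route

Step 1
Reactants: 1 (S)-5-(hydroxymethyl)dihydrofuran-2(3H)-one
Product: 2 (S)-5-oxotetrahydrofuran-2-carbaldehyde
Conditions: Dess–Martin periodinane, CH2Cl2, 0 °C → rt; filtered and used crude
Reagents that add atoms: none
Why: Dess–Martin oxidation stops at the aldehyde under non-basic conditions, so the O-bearing stereocentre (future C6) α to the new aldehyde should not epimerise.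

Step 2
Reactants: 2 (S)-5-oxotetrahydrofuran-2-carbaldehyde
Product: 3 (S)-5-vinyldihydrofuran-2(3H)-one
Conditions: Ph3PCH3Br, KHMDS, THF, 0 °C; then 2, −78 → 0 °C
Reagents that add atoms: methyltriphenylphosphonium bromide (C[P+](c1ccccc1)(c1ccccc1)c1ccccc1.[Br-])
Why: Wittig methylenation with the non-stabilised ylide at low temperature should convert the aldehyde, far more electrophilic than the lactone, before α-epimerisation competes; no new stereocentre.

Step 3
Reactants: 3 (S)-5-vinyldihydrofuran-2(3H)-one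
Product: 5 (3R,5S)-3-methyl-5-vinyldihydrofuran-2(3H)-one, via lithium enolate 4 (not isolated)
Conditions: LDA, THF, −78 °C; MeI, −78 → −40 °C
Reagents that add atoms: iodomethane (CI)
Why: Enolate alkylation installs the C4 methyl group, expected mainly anti to the vinyl group; the configuration at this carbon is irrelevant because it is re-enolised in step 4.

Step 4
Reactants: 5 (3R,5S)-3-methyl-5-vinyldihydrofuran-2(3H)-one
Product: 7 (3R,5S)-3-hydroxy-3-methyl-5-vinyldihydrofuran-2(3H)-one, via sodium enolate 6 (not isolated)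
Conditions: NaHMDS, THF, −78 °C; 2-(benzenesulfonyl)-3-phenyloxaziridine, −78 °C; aq. NH4Cl
Reagents that add atoms: 2-(benzenesulfonyl)-3-phenyloxaziridine (O=S(=O)(N1OC1c1ccccc1)c1ccccc1)
Why: Davis enolate hydroxylation delivers oxygen to the planar tetrasubstituted enolate on the face anti to the C5 vinyl group (1,3-induction in the five-membered ring), which should set the tertiary carbinol (future C4) with OH trans to vinyl.

Step 5
Reactants: 7 (3R,5S)-3-hydroxy-3-methyl-5-vinyldihydrofuran-2(3H)-one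
Product: 8 (3R,5S)-3-methyl-3-[(trimethylsilyl)oxy]-5-vinyldihydrofuran-2(3H)-one
Conditions: TMSCl, imidazole, DMF, 0 °C → rt
Reagents that add atoms: chlorotrimethylsilane (C[Si](C)(C)Cl)
Why: Silylation masks the acidic tertiary OH so that only one equivalent of acetylide is consumed in step 11, and the TMS ether can later be removed without touching a TBS ether; no stereocentre is touched.

Step 6
Reactants: 9 (E)-but-2-en-1-ol
Product: 10 [(2R,3R)-3-methyloxiran-2-yl]methanol
Conditions: Ti(OiPr)4 (cat.), D-(−)-diethyl tartrate (cat.), t-BuOOH, 4 Å MS, CH2Cl2, −20 °C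
Reagents that add atoms: tert-butyl hydroperoxide (CC(C)(C)OO)
Why: Sharpless asymmetric epoxidation of the (E)-allylic alcohol with the D-(−)-tartrate ligand should give the (2R,3R)-epoxy alcohol by reagent control, fixing the future C9 and, after inversion in step 7, C10.

Step 7
Reactants: 10 [(2R,3R)-3-methyloxiran-2-yl]methanol
Product: 12 (2S,3R)-3-methylpent-4-yne-1,2-diol, via C-silyl alkynediol 11 (not isolated)
Conditions: TMSC≡CH, n-BuLi, Et2AlCl, toluene, 0 °C; then 10, 0 °C → rt; aq. Rochelle salt; then K2CO3 (cat.), MeOH, rt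
Reagents that add atoms: ethynyltrimethylsilane (C#C[Si](C)(C)C)
Why: The alkynylalane, bound to the substrate as an aluminium alkoxide, opens the 2,3-epoxy alcohol at C3 with SN2 inversion, turning the trans-epoxide into the syn methyl/hydroxy pair (future C10/C9); methanolysis then removes the alkynyl silyl group.

Step 8
Reactants: 12 (2S,3R)-3-methylpent-4-yne-1,2-diol
Product: 13 (4S)-4-[(2R)-but-3-yn-2-yl]-2-(4-methoxyphenyl)-1,3-dioxolane
Conditions: 4-MeOC6H4CH(OMe)2, PPTS (cat.), CH2Cl2, rt
Reagents that add atoms: 4-methoxybenzaldehyde dimethyl acetal (COC(OC)c1ccc(OC)cc1)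
Why: Acid-catalysed transacetalisation of the 1,2-diol gives the five-membered p-methoxybenzylidene acetal, which prepares the regioselective differentiation of the two oxygens.

Step 9
Reactants: 13 (4S)-4-[(2R)-but-3-yn-2-yl]-2-(4-methoxyphenyl)-1,3-dioxolane
Product: 14 (2S,3R)-2-[(4-methoxybenzyl)oxy]-3-methylpent-4-yn-1-ol
Conditions: DIBAL-H, CH2Cl2, −78 → 0 °C; aq. Rochelle salt
Reagents that add atoms: none
Why: Reductive acetal opening with DIBAL-H, which coordinates the less hindered primary oxygen and cleaves that C–O bond, should leave the PMB group on the secondary oxygen (future C9) and free the primary alcohol (future C8).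

Step 10
Reactants: 14 (2S,3R)-2-[(4-methoxybenzyl)oxy]-3-methylpent-4-yn-1-ol
Product: 15 tert-butyl{[(2S,3R)-2-[(4-methoxybenzyl)oxy]-3-methylpent-4-yn-1-yl]oxy}dimethylsilane
Conditions: TBSCl, imidazole, DMF, rt
Reagents that add atoms: tert-butylchlorodimethylsilane (CC(C)(C)[Si](C)(C)Cl)
Why: Standard silylation protects the primary alcohol as an ether that should survive the acetylide, gold, esterification and metathesis steps and is removable with HF.

Step 11
Reactants: 15 tert-butyl{[(2S,3R)-2-[(4-methoxybenzyl)oxy]-3-methylpent-4-yn-1-yl]oxy}dimethylsilane; 8 (3R,5S)-3-methyl-3-[(trimethylsilyl)oxy]-5-vinyldihydrofuran-2(3H)-one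
Product: 18 (3S,5R,9R,10S)-11-[(tert-butyldimethylsilyl)oxy]-3,5-dihydroxy-10-[(4-methoxybenzyl)oxy]-5,9-dimethylundec-1-en-7-yn-6-one, via lithium acetylide 16 (not isolated), via O-silyl ynone 17 (not isolated)
Conditions: 15, n-BuLi, THF, −78 °C; then 8, −78 → −40 °C; aq. NH4Cl; then citric acid, MeOH, rt
Reagents that add atoms: none
Why: Acyl addition of the lithium acetylide to the γ-lactone (no α-proton, so no enolisation) stops at the tetrahedral intermediate and on quench gives the ring-opened ynone with C6–OH free, and mild acidic methanolysis removes only the tertiary TMS ether; no stereocentre is touched.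

Step 12
Reactants: 18 (3S,5R,9R,10S)-11-[(tert-butyldimethylsilyl)oxy]-3,5-dihydroxy-10-[(4-methoxybenzyl)oxy]-5,9-dimethylundec-1-en-7-yn-6-one
Product: 19 (2R)-5-{(2S,3S)-4-[(tert-butyldimethylsilyl)oxy]-3-[(4-methoxybenzyl)oxy]butan-2-yl}-2-[(2S)-2-hydroxybut-3-en-1-yl]-2-methylfuran-3(2H)-one
Conditions: Ph3PAuNTf2 (3 mol %), toluene, rt
Reagents that add atoms: none
Why: Gold(I)-catalysed 5-endo-dig cyclisation of the α′-hydroxy ynone (C4–OH onto alkyne carbon C1, then protodeauration) gives the 3(2H)-furanone under neutral conditions, which protects C10 (γ to the ketone) from epimerisation; any lactol form of 18 should funnel to the same product.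

Step 13
Reactants: 19 (2R)-5-{(2S,3S)-4-[(tert-butyldimethylsilyl)oxy]-3-[(4-methoxybenzyl)oxy]butan-2-yl}-2-[(2S)-2-hydroxybut-3-en-1-yl]-2-methylfuran-3(2H)-one; 20 2-(bromomethyl)prop-2-enoic acid
Product: 21 (2S)-1-[(2R)-5-{(2S,3S)-4-[(tert-butyldimethylsilyl)oxy]-3-[(4-methoxybenzyl)oxy]butan-2-yl}-2-methyl-3-oxo-2,3-dihydrofuran-2-yl]but-3-en-2-yl 2-(bromomethyl)prop-2-enoate
Conditions: DIC, DMAP (5 mol %), CH2Cl2, 0 °C
Reagents that add atoms: none
Why: Steglich-type carbodiimide esterification of the only free hydroxyl (C6–OH), run cold with only catalytic DMAP so that acyl transfer outruns attack on the allylic bromide, attaches C11–C13 with retention at C6.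

Step 14
Reactants: 21 (2S)-1-[(2R)-5-{(2S,3S)-4-[(tert-butyldimethylsilyl)oxy]-3-[(4-methoxybenzyl)oxy]butan-2-yl}-2-methyl-3-oxo-2,3-dihydrofuran-2-yl]but-3-en-2-yl 2-(bromomethyl)prop-2-enoate
Product: 22 (5S)-3-(bromomethyl)-5-{[(2R)-5-{(2S,3S)-4-[(tert-butyldimethylsilyl)oxy]-3-[(4-methoxybenzyl)oxy]butan-2-yl}-2-methyl-3-oxo-2,3-dihydrofuran-2-yl]methyl}furan-2(5H)-one
Conditions: Grubbs second-generation catalyst (10 mol %), toluene, 80 °C, 5 mM
Reagents that add atoms: none
Why: Ring-closing metathesis between the C6 vinyl group and the 1,1-disubstituted acrylate closes the five-membered but-2-enolide with loss of ethene; ruthenium carbenes tolerate allylic bromides and the trisubstituted push–pull furanone alkene should be inert.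

Step 15
Reactants: 22 (5S)-3-(bromomethyl)-5-{[(2R)-5-{(2S,3S)-4-[(tert-butyldimethylsilyl)oxy]-3-[(4-methoxybenzyl)oxy]butan-2-yl}-2-methyl-3-oxo-2,3-dihydrofuran-2-yl]methyl}furan-2(5H)-one
Product: 23 (5S)-3-(bromomethyl)-5-{[(2R)-5-{(2S,3S)-4-hydroxy-3-[(4-methoxybenzyl)oxy]butan-2-yl}-2-methyl-3-oxo-2,3-dihydrofuran-2-yl]methyl}furan-2(5H)-one
Conditions: HF (48 % aq.), MeCN, 0 °C
Reagents that add atoms: none
Why: Acidic fluoride cleaves the primary TBS ether without any nucleophilic base, so the allylic bromide, the PMB ether, the base-sensitive butenolide (acidic C6–H) and the furanone should survive.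

Step 16
Reactants: 23 (5S)-3-(bromomethyl)-5-{[(2R)-5-{(2S,3S)-4-hydroxy-3-[(4-methoxybenzyl)oxy]butan-2-yl}-2-methyl-3-oxo-2,3-dihydrofuran-2-yl]methyl}furan-2(5H)-one
Product: 24 (2S,3S)-3-[(5R)-5-{[(2S)-4-(bromomethyl)-5-oxo-2,5-dihydrofuran-2-yl]methyl}-5-methyl-4-oxo-4,5-dihydrofuran-2-yl]-2-[(4-methoxybenzyl)oxy]butanal
Conditions: Dess–Martin periodinane, NaHCO3, CH2Cl2, 0 °C → rt; used directly
Reagents that add atoms: none
Why: Buffered Dess–Martin oxidation gives the α-alkoxy aldehyde without base, so C9 (α) and C10 should not epimerise and the allylic bromide is untouched.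

Step 17
Reactants: 24 (2S,3S)-3-[(5R)-5-{[(2S)-4-(bromomethyl)-5-oxo-2,5-dihydrofuran-2-yl]methyl}-5-methyl-4-oxo-4,5-dihydrofuran-2-yl]-2-[(4-methoxybenzyl)oxy]butanal
Product: 26 8-O-deacyl-9-O-(4-methoxybenzyl) derivative of the target (C8–OH free; all six stereocentres as in 28), via allylchromium(III) species 25 (not isolated)
Conditions: CrCl2 (8 equiv), THF, rt, slow addition of 24 (final ≤ 2 mM); aq. NH4Cl
Reagents that add atoms: none
Why: Cr(II) inserts into the allylic C13–Br bond by two one-electron transfers to give allylchromium(III) 25, which adds through its γ-carbon C7 to the C8 aldehyde in a closed six-membered transition state, the allylic transposition turning the but-2-enolide into the α-methylene-γ-butyrolactone (C11=C13) and leaving C8–OH after work-up. The closest known reaction type is the intramolecular Nozaki–Hiyama (Barbier-type) allylation used to close medium and large carbocycles fused to α-methylene lactones, together with the intermolecular Barbier reaction of 3-(bromomethyl)but-2-enolides with aldehydes. The nine-membered ring C6–C5–C4–O–C1–C10–C9–C8–C7 closes in a 9-exo-trig mode (C7 onto the exocyclic C8=O). C7 is controlled by the C6 stereocentre, because the aldehyde must reach the butenolide face anti to the C5 substituent, which gives the trans 6,7-fusion. C8 is controlled by the chair transition state with the C9 substituent equatorial (analysis of this chair leads to the 7,8-relationship of the target), and the α-OPMB group can chelate Cr(III), so the Cram-chelate preference (8,9-syn) is matched with it. The step needs chemoselectivity for the aldehyde over the furanone ketone and the lactone (secured by the aldehyde-selective organochromium), γ-regioselectivity (inherent to allylchromium) and ring closure over oligomerisation (secured by slow addition at high dilution and by the rigid furanone and butenolide, which leave only five rotatable bonds between C7 and C8).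

Step 18
Reactants: 26 8-O-deacyl-9-O-(4-methoxybenzyl) derivative of the target
Product: 27 9-O-(4-methoxybenzyl) ether of the target (C8 isobutyrate; all six stereocentres as in 28)
Conditions: (i-PrCO)2O, Et3N, DMAP (cat.), CH2Cl2, 0 °C → rt
Reagents that add atoms: isobutyric anhydride (CC(C)C(=O)OC(=O)C(C)C)
Why: DMAP-catalysed acylation of the single free hydroxyl (C8–OH) gives the isobutyrate with retention, and because the C9 oxygen is still a PMB ether there is no regiochemical issue or acyl migration.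

Step 19
Reactants: 27 9-O-(4-methoxybenzyl) ether of the target
Product: 28 (4R,6S,7R,8S,9S,10S)-1,4-epoxy-9-hydroxy-8-(2-methylpropanoyloxy)-3-oxogermacra-1,11(13)-dien-12,6-olide (CNP0141385.1)
Conditions: DDQ, CH2Cl2/pH 7 buffer, 0 °C → rt
Reagents that add atoms: none
Why: Oxidative PMB cleavage with DDQ (single-electron oxidation of the electron-rich arene, then hydrolysis of the oxocarbenium ion) under buffered non-basic conditions should free C9–OH without acyl migration from C8 or damage to the α-methylene lactone; no stereocentre is touched.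

## Compound list

1 | (S)-5-(hydroxymethyl)dihydrofuran-2(3H)-one | O=C1O[C@H](CO)CC1 | starting material
2 | (S)-5-oxotetrahydrofuran-2-carbaldehyde | O=C1O[C@H](C=O)CC1 | intermediate
3 | (S)-5-vinyldihydrofuran-2(3H)-one | O=C1O[C@H](C=C)CC1 | intermediate
4 | lithium enolate of 3 | [Li]OC1=CC[C@@H](C=C)O1 | intermediate (not isolated)
5 | (3R,5S)-3-methyl-5-vinyldihydrofuran-2(3H)-one (trans, expected major) | O=C1O[C@H](C=C)C[C@H]1C | intermediate
6 | sodium enolate of 5 | [Na]OC1=C(C)C[C@@H](C=C)O1 | intermediate (not isolated)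
7 | (3R,5S)-3-hydroxy-3-methyl-5-vinyldihydrofuran-2(3H)-one | O=C1O[C@H](C=C)C[C@@]1(C)O | intermediate
8 | (3R,5S)-3-methyl-3-[(trimethylsilyl)oxy]-5-vinyldihydrofuran-2(3H)-one | O=C1O[C@H](C=C)C[C@@]1(C)O[Si](C)(C)C | intermediate
9 | (E)-but-2-en-1-ol | C/C=C/CO | starting material
10 | [(2R,3R)-3-methyloxiran-2-yl]methanol | C[C@H]1O[C@@H]1CO | intermediate
11 | (2S,3R)-3-methyl-5-(trimethylsilyl)pent-4-yne-1,2-diol | C[Si](C)(C)C#C[C@@H](C)[C@H](O)CO | intermediate (not isolated)
12 | (2S,3R)-3-methylpent-4-yne-1,2-diol | C#C[C@@H](C)[C@H](O)CO | intermediate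
13 | (4S)-4-[(2R)-but-3-yn-2-yl]-2-(4-methoxyphenyl)-1,3-dioxolane (acetal carbon: epimer mixture) | C#C[C@@H](C)[C@H]1COC(O1)c1ccc(OC)cc1 | intermediate
14 | (2S,3R)-2-[(4-methoxybenzyl)oxy]-3-methylpent-4-yn-1-ol | C#C[C@@H](C)[C@H](OCc1ccc(OC)cc1)CO | intermediate
15 | tert-butyl{[(2S,3R)-2-[(4-methoxybenzyl)oxy]-3-methylpent-4-yn-1-yl]oxy}dimethylsilane | C#C[C@@H](C)[C@H](OCc1ccc(OC)cc1)CO[Si](C)(C)C(C)(C)C | intermediate
16 | lithium acetylide of 15 | [Li]C#C[C@@H](C)[C@H](OCc1ccc(OC)cc1)CO[Si](C)(C)C(C)(C)C | intermediate (not isolated)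
17 | (3S,5R,9R,10S)-11-[(tert-butyldimethylsilyl)oxy]-3-hydroxy-10-[(4-methoxybenzyl)oxy]-5,9-dimethyl-5-[(trimethylsilyl)oxy]undec-1-en-7-yn-6-one | C=C[C@@H](O)C[C@@](C)(O[Si](C)(C)C)C(=O)C#C[C@@H](C)[C@H](OCc1ccc(OC)cc1)CO[Si](C)(C)C(C)(C)C | intermediate (not isolated)
18 | (3S,5R,9R,10S)-11-[(tert-butyldimethylsilyl)oxy]-3,5-dihydroxy-10-[(4-methoxybenzyl)oxy]-5,9-dimethylundec-1-en-7-yn-6-one | C=C[C@@H](O)C[C@@](C)(O)C(=O)C#C[C@@H](C)[C@H](OCc1ccc(OC)cc1)CO[Si](C)(C)C(C)(C)C | intermediate
19 | (2R)-5-{(2S,3S)-4-[(tert-butyldimethylsilyl)oxy]-3-[(4-methoxybenzyl)oxy]butan-2-yl}-2-[(2S)-2-hydroxybut-3-en-1-yl]-2-methylfuran-3(2H)-one | C=C[C@@H](O)C[C@@]1(C)OC(=CC1=O)[C@@H](C)[C@H](OCc1ccc(OC)cc1)CO[Si](C)(C)C(C)(C)C | intermediate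
20 | 2-(bromomethyl)prop-2-enoic acid | C=C(CBr)C(=O)O | starting material
21 | (2S)-1-[(2R)-5-{(2S,3S)-4-[(tert-butyldimethylsilyl)oxy]-3-[(4-methoxybenzyl)oxy]butan-2-yl}-2-methyl-3-oxo-2,3-dihydrofuran-2-yl]but-3-en-2-yl 2-(bromomethyl)prop-2-enoate | C=C[C@@H](OC(=O)C(=C)CBr)C[C@@]1(C)OC(=CC1=O)[C@@H](C)[C@H](OCc1ccc(OC)cc1)CO[Si](C)(C)C(C)(C)C | intermediate
22 | (5S)-3-(bromomethyl)-5-{[(2R)-5-{(2S,3S)-4-[(tert-butyldimethylsilyl)oxy]-3-[(4-methoxybenzyl)oxy]butan-2-yl}-2-methyl-3-oxo-2,3-dihydrofuran-2-yl]methyl}furan-2(5H)-one | BrCC1=C[C@H](C[C@@]2(C)OC(=CC2=O)[C@@H](C)[C@H](OCc3ccc(OC)cc3)CO[Si](C)(C)C(C)(C)C)OC1=O | intermediate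
23 | (5S)-3-(bromomethyl)-5-{[(2R)-5-{(2S,3S)-4-hydroxy-3-[(4-methoxybenzyl)oxy]butan-2-yl}-2-methyl-3-oxo-2,3-dihydrofuran-2-yl]methyl}furan-2(5H)-one | BrCC1=C[C@H](C[C@@]2(C)OC(=CC2=O)[C@@H](C)[C@H](OCc3ccc(OC)cc3)CO)OC1=O | intermediate
24 | (2S,3S)-3-[(5R)-5-{[(2S)-4-(bromomethyl)-5-oxo-2,5-dihydrofuran-2-yl]methyl}-5-methyl-4-oxo-4,5-dihydrofuran-2-yl]-2-[(4-methoxybenzyl)oxy]butanal | BrCC1=C[C@H](C[C@@]2(C)OC(=CC2=O)[C@@H](C)[C@H](OCc3ccc(OC)cc3)C=O)OC1=O | intermediate
25 | allylchromium(III) dichloride derived from 24 (Cr on C13) | Cl[Cr](Cl)CC1=C[C@H](C[C@@]2(C)OC(=CC2=O)[C@@H](C)[C@H](OCc3ccc(OC)cc3)C=O)OC1=O | intermediate (not isolated)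
26 | 8-O-deacyl-9-O-(4-methoxybenzyl) derivative of the target: 1,4-epoxy-8-hydroxy-9-[(4-methoxybenzyl)oxy]-3-oxogermacra-1,11(13)-dien-12,6-olide with all six stereocentres as in 28 | C=C1C(=O)O[C@H]2C[C@@]3(C)OC(=CC3=O)[C@@H](C)[C@H](OCc4ccc(OC)cc4)[C@@H](O)[C@H]12 | intermediate
27 | 9-O-(4-methoxybenzyl) ether of the target: (4R,6S,7R,8S,9S,10S)-1,4-epoxy-9-[(4-methoxybenzyl)oxy]-8-(2-methylpropanoyloxy)-3-oxogermacra-1,11(13)-dien-12,6-olide | C=C1C(=O)O[C@H]2C[C@@]3(C)OC(=CC3=O)[C@@H](C)[C@H](OCc4ccc(OC)cc4)[C@@H](OC(=O)C(C)C)[C@H]12 | intermediate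
28 | (4R,6S,7R,8S,9S,10S)-1,4-epoxy-9-hydroxy-8-(2-methylpropanoyloxy)-3-oxogermacra-1,11(13)-dien-12,6-olide (CNP0141385.1) | C=C1C(=O)O[C@H]2C[C@@]3(C)OC(=CC3=O)[C@@H](C)[C@H](O)[C@@H](OC(=O)C(C)C)[C@H]12 | target

## Step count and risks

Total steps: 19. Longest linear sequence: 14 (steps 1–5 or 6–10, then 11–19).

Steps most likely to fail:

1. Step 17. What may go wrong: the strained ring-closing transition state may override the chair/chelate preference and deliver the wrong face of the aldehyde (C8 epimer), and intermolecular allylation may compete. Fallback: set C8 in a separate operation rather than in the ring closure. Setting out from 24, the same chromium-mediated closure (or its indium-mediated variant in THF/H2O) is taken to the C8-epimeric alcohol 8-epi-26 F1. Mitsunobu esterification of F1 with isobutyric acid (PPh3, DIAD, THF, 0 °C) installs the ester with inversion at C8 and comes back to the route at 27.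

2. Step 14. What may go wrong: slow turnover on the electron-poor 1,1-disubstituted alkene, and loss of the allylic bromide by alkylation of the catalyst's ligands. Fallback: keep bromine out of the metathesis and introduce it afterwards. Setting out from 19, acylation with acryloyl chloride (i-Pr2NEt, CH2Cl2) gives the acrylate of 19 F2. Morita–Baylis–Hillman reaction with aqueous formaldehyde (DABCO, dioxane/H2O) gives the 2-(hydroxymethyl)acrylate of 19 F3. Ring-closing metathesis gives the 3-(hydroxymethyl)but-2-enolide F4. Appel bromination (CBr4, PPh3, CH2Cl2, 0 °C) comes back to the route at 22.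

3. Step 4. What may go wrong: poor facial selectivity in the enolate hydroxylation, because the vinyl group is a small directing group. Fallback: direct the hydroxylation with a bulky group and build the vinyl group last. Setting out from 1, silylation (TBDPSCl, imidazole) gives the silyl ether (S)-5-{[(tert-butyldiphenylsilyl)oxy]methyl}dihydrofuran-2(3H)-one F5. Methylation (LDA, MeI) gives the 3-methyl lactone F6. Hydroxylation (NaHMDS, the same oxaziridine) anti to the large CH2OSi group gives the tertiary alcohol F7. Desilylation (HF·pyridine) gives the diol (3R,5S)-3-hydroxy-5-(hydroxymethyl)-3-methyldihydrofuran-2(3H)-one F8. Dess–Martin oxidation gives the aldehyde (2S,4R)-4-hydroxy-4-methyl-5-oxotetrahydrofuran-2-carbaldehyde F9. Wittig methylenation (excess Ph3P=CH2, −78 °C) comes back to the route at 7.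

Further compounds
F1 | step 17 | 8-epi-26 (C8 epimer of the macrocyclic alcohol 26) | C=C1C(=O)O[C@H]2C[C@@]3(C)OC(=CC3=O)[C@@H](C)[C@H](OCc4ccc(OC)cc4)[C@H](O)[C@H]12
F2 | step 14 | acrylate ester of 19 at C6–O | C=C[C@@H](OC(=O)C=C)C[C@@]1(C)OC(=CC1=O)[C@@H](C)[C@H](OCc1ccc(OC)cc1)CO[Si](C)(C)C(C)(C)C
F3 | step 14 | 2-(hydroxymethyl)acrylate ester of 19 at C6–O | C=C[C@@H](OC(=O)C(=C)CO)C[C@@]1(C)OC(=CC1=O)[C@@H](C)[C@H](OCc1ccc(OC)cc1)CO[Si](C)(C)C(C)(C)C
F4 | step 14 | 3-(hydroxymethyl)but-2-enolide analogue of 22 (CH2OH in place of CH2Br) | OCC1=C[C@H](C[C@@]2(C)OC(=CC2=O)[C@@H](C)[C@H](OCc3ccc(OC)cc3)CO[Si](C)(C)C(C)(C)C)OC1=O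
F5 | step 4 | (S)-5-{[(tert-butyldiphenylsilyl)oxy]methyl}dihydrofuran-2(3H)-one | O=C1O[C@H](CO[Si](c2ccccc2)(c2ccccc2)C(C)(C)C)CC1
F6 | step 4 | (3R,5S)-5-{[(tert-butyldiphenylsilyl)oxy]methyl}-3-methyldihydrofuran-2(3H)-one | O=C1O[C@H](CO[Si](c2ccccc2)(c2ccccc2)C(C)(C)C)C[C@H]1C
F7 | step 4 | (3R,5S)-5-{[(tert-butyldiphenylsilyl)oxy]methyl}-3-hydroxy-3-methyldihydrofuran-2(3H)-one | O=C1O[C@H](CO[Si](c2ccccc2)(c2ccccc2)C(C)(C)C)C[C@@]1(C)O
F8 | step 4 | (3R,5S)-3-hydroxy-5-(hydroxymethyl)-3-methyldihydrofuran-2(3H)-one | O=C1O[C@H](CO)C[C@@]1(C)O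
F9 | step 4 | (2S,4R)-4-hydroxy-4-methyl-5-oxotetrahydrofuran-2-carbaldehyde | O=C1O[C@H](C=O)C[C@@]1(C)O
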